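**Retrosynthetic overview**
1. Endgame: the C3 ketone comes from the allylic alcohol (MnO2, last step), the C8 ester from angelic acid, the C11 methylene from a Mannich methylenation, and the C8 oxygen from an exocyclic C8 methylene (ozonolysis, then reduction directed by the C10 hydroxyl).
2. Key disconnection C9–C10: the strategy rests on the C1(OH)–C10(OH)(CH3)–C9H2–C8 segment of the ten-membered carbocycle, which is an α-hydroxy tertiary homoallylic carbinol once C8 carries =CH2. It opens to a C10 methyl ketone next to the free C1 hydroxyl and a 2-(bromomethyl)vinyl group on C7 (indium Barbier ring closure).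
3. Seco bromide: C3–C4 bond by Nozaki–Hiyama–Kishi coupling of a (Z)-vinyl iodide lactone with a keto aldehyde whose C1 centre comes from (S)-α-hydroxy-γ-butyrolactone (the chiral-pool lactone related to (S)-malic acid).
4. cis-Lactone (C6, C7): enantioselective anti-allylation of (Z)-3-iodobut-2-enal with a γ-(methoxycarbonylmethyl)-β-methylallyl bromide, lactonisation, then allylic oxidation of the isopropenyl methyl to install the C9 oxygen.
5. Ring order: γ-lactone first (step 6), ten-membered carbocycle second (step 16).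

Key step: step 16

Remark: germacrane numbering is used (lactone C6–O–C12(=O)–C11–C7); the Nozaki–Hiyama–Kishi coupling is assumed to give mainly the 1,3-anti (3S) carbinol, which is the epimer drawn, and the 3-epimer would serve equally because C3 ends as a ketone.

**Route**

Step 1
Reactants: 1 but-2-yn-1-ol
Product: 3 (Z)-3-iodobut-2-en-1-ol, via cyclic vinylalanate 2 (not isolated)
Conditions: NaAlH2(OCH2CH2OCH3)2, THF, 0 °C to rt; then I2, THF, −78 °C
Reagents that add atoms: iodine, II
Why: Hydroxyl-directed trans-hydroalumination places aluminium on C3 in a five-membered alkoxyalanate and iodinolysis with retention should give the (Z)-iodoalkene that becomes the (Z)-C4=C5 bond with its C15 methyl.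

Step 2
Reactants: 3 (Z)-3-iodobut-2-en-1-ol
Product: 4 (Z)-3-iodobut-2-enal
Conditions: MnO2, CH2Cl2, rt, dark; used at once
Reagents that add atoms: none
Why: Neutral MnO2 oxidation of an allylic alcohol should leave the (Z)-geometry of the sensitive β-iodo enal intact.

Step 3
Reactants: 5 4-methylpent-3-enoic acid
Product: 6 methyl 4-methylpent-3-enoate
Conditions: MeI, KHCO3, DMF, rt
Reagents that add atoms: iodomethane, CI
Why: Carboxylate O-alkylation (SN2) esterifies without acid, which would lactonise this alkenoic acid, and without base strong enough to move the double bond into conjugation.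

Step 4
Reactants: 6 methyl 4-methylpent-3-enoate
Product: 7 methyl (E)-5-hydroxy-4-methylpent-3-enoate
Conditions: SeO2 (0.5 equiv), t-BuOOH, CH2Cl2, 0 °C to rt
Reagents that add atoms: selenium dioxide, O=[Se]=O (transfers the oxygen); tert-butyl hydroperoxide, CC(C)(C)OO (re-forms it)
Why: Riley allylic oxidation (ene reaction, then [2,3]-shift) of a gem-dimethyl trisubstituted alkene is selective for the (E)-methyl group.

Step 5
Reactants: 7 methyl (E)-5-hydroxy-4-methylpent-3-enoate
Product: 8 methyl (E)-5-bromo-4-methylpent-3-enoate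
Conditions: CBr4, PPh3, CH2Cl2, 0 °C
Reagents that add atoms: carbon tetrabromide, BrC(Br)(Br)Br
Why: Appel bromination of a primary allylic alcohol proceeds under neutral conditions that keep the β,γ-unsaturated ester and the (E)-geometry.

Step 6
Reactants: 4 (Z)-3-iodobut-2-enal; 8 methyl (E)-5-bromo-4-methylpent-3-enoate
Product: 12 (4R,5R)-5-[(Z)-2-iodoprop-1-en-1-yl]-4-(prop-1-en-2-yl)dihydrofuran-2(3H)-one, via allylchromium species 9 (not isolated), via silyl ether 10 (not isolated), via hydroxy ester 11 (not isolated)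
Conditions: CrCl2 (10 mol%, nickel-free), chiral 1,8-bis(4-isopropyl-4,5-dihydrooxazol-2-yl)carbazole ligand (12 mol%, enantiomer chosen for the 3R,4R adduct), Mn powder, Me3SiCl, i-Pr2NEt, THF, rt; then 1 M HCl, THF; then TsOH·H2O (cat.), toluene, 50 °C
Reagents that add atoms: none
Why: In this catalytic enantioselective Nozaki–Hiyama allylation the σ-allylchromium adds through its γ-carbon in a chair transition state with the CH2CO2Me arm equatorial, which should give the anti adduct (C6 and C7 set together, absolute sense set by the ligand), and acid lactonisation of an anti γ-hydroxy ester necessarily gives the cis-4,5-disubstituted γ-lactone.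

Step 7
Reactants: 12 (4R,5R)-5-[(Z)-2-iodoprop-1-en-1-yl]-4-(prop-1-en-2-yl)dihydrofuran-2(3H)-one
Product: 13 (4R,5R)-4-(3-hydroxyprop-1-en-2-yl)-5-[(Z)-2-iodoprop-1-en-1-yl]dihydrofuran-2(3H)-one
Conditions: SeO2 (0.5 equiv), t-BuOOH, CH2Cl2, rt
Reagents that add atoms: selenium dioxide, O=[Se]=O (transfers the oxygen); tert-butyl hydroperoxide, CC(C)(C)OO (re-forms it)
Why: Riley oxidation of an isopropenyl group attacks its methyl and not the allylic methine, while the iodine-bearing alkene is too electron-poor for the ene step, so the C9 oxygen is installed before any other electron-rich alkene is present.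

Step 8
Reactants: 13 (4R,5R)-4-(3-hydroxyprop-1-en-2-yl)-5-[(Z)-2-iodoprop-1-en-1-yl]dihydrofuran-2(3H)-one
Product: 14 (4R,5R)-5-[(Z)-2-iodoprop-1-en-1-yl]-4-[3-(triethylsilyloxy)prop-1-en-2-yl]dihydrofuran-2(3H)-one
Conditions: Et3SiCl, imidazole, CH2Cl2, 0 °C
Reagents that add atoms: chlorotriethylsilane, CC[Si](Cl)(CC)CC
Why: Silylation of the primary allylic alcohol gives an ether that survives the chromium coupling and is later cleaved together with the C1 silyl ether.

Step 9
Reactants: 15 (S)-3-hydroxydihydrofuran-2(3H)-one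
Product: 16 (S)-3-(triethylsilyloxy)dihydrofuran-2(3H)-one
Conditions: Et3SiCl, imidazole, DMF, 0 °C to rt
Reagents that add atoms: chlorotriethylsilane, CC[Si](Cl)(CC)CC
Why: Standard silylation protects the chiral-pool hydroxyl that becomes the C1 carbinol.

Step 10
Reactants: 16 (S)-3-(triethylsilyloxy)dihydrofuran-2(3H)-one
Product: 18 (S)-5-hydroxy-3-(triethylsilyloxy)pentan-2-one, via lithium hemiketalate 17 (not isolated)
Conditions: MeLi (1.05 equiv), THF, −78 °C; then sat. NH4Cl, −78 °C to rt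
Reagents that add atoms: methyllithium, [Li]C
Why: Mono-addition of MeLi to the lactone should stop at the lithium hemiketalate at −78 °C, and protonation releases the C10 methyl ketone (in equilibrium with its cyclic hemiketal) without touching the C1 centre.

Step 11
Reactants: 18 (S)-5-hydroxy-3-(triethylsilyloxy)pentan-2-one
Product: 19 (S)-4-oxo-3-(triethylsilyloxy)pentanal
Conditions: Dess–Martin periodinane, NaHCO3, CH2Cl2, 0 °C; used crude
Reagents that add atoms: none
Why: Buffered Dess–Martin oxidation of the open-chain primary alcohol gives the C3 aldehyde under conditions mild enough to avoid β-elimination of the silyloxy group.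

Step 12
Reactants: 14 (4R,5R)-5-[(Z)-2-iodoprop-1-en-1-yl]-4-[3-(triethylsilyloxy)prop-1-en-2-yl]dihydrofuran-2(3H)-one; 19 (S)-4-oxo-3-(triethylsilyloxy)pentanal
Product: 21 (4R,5S)-5-[(1Z,3S,5S)-3-hydroxy-2-methyl-6-oxo-5-(triethylsilyloxy)hept-1-en-1-yl]-4-[3-(triethylsilyloxy)prop-1-en-2-yl]dihydrofuran-2(3H)-one, via alkenylchromium species 20 (not isolated)
Conditions: CrCl2 (4 equiv), NiCl2 (1 mol%), DMSO, rt
Reagents that add atoms: none
Why: In this Nozaki–Hiyama–Kishi coupling zerovalent nickel inserts into the C4–I bond with retention of the (Z)-geometry and the alkenylchromium adds only to the aldehyde (ketone, lactone and silyl ethers are inert), the C3 carbinol forming mainly as the 1,3-anti (3S) epimer by polar 1,3-induction from the β-silyloxy centre.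

Step 13
Reactants: 21 (the C3 alcohol from step 12)
Product: 22 (4R,5S)-5-[(1Z,3S,5S)-3-(tert-butyldimethylsilyloxy)-2-methyl-6-oxo-5-(triethylsilyloxy)hept-1-en-1-yl]-4-[3-(triethylsilyloxy)prop-1-en-2-yl]dihydrofuran-2(3H)-one
Conditions: t-BuMe2SiOTf, 2,6-lutidine, CH2Cl2, −78 °C
Reagents that add atoms: tert-butyldimethylsilyl triflate, CC(C)(C)[Si](C)(C)OS(=O)(=O)C(F)(F)F
Why: Silylation of the secondary allylic alcohol traps the open-chain form of the γ-hydroxy ketone and keeps C3 as an sp3 centre that cannot compete with C10 in the ring closure.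

Step 14
Reactants: 22 (the tris-silyl ether from step 13)
Product: 23 (4R,5S)-5-[(1Z,3S,5S)-3-(tert-butyldimethylsilyloxy)-5-hydroxy-2-methyl-6-oxohept-1-en-1-yl]-4-(3-hydroxyprop-1-en-2-yl)dihydrofuran-2(3H)-one
Conditions: PPTS (cat.), MeOH, 0 °C to rt
Reagents that add atoms: none
Why: Acid-catalysed methanolysis cleaves both triethylsilyl ethers far faster than the secondary tert-butyldimethylsilyl ether, which frees the C9 and C1 hydroxyls in one operation.

Step 15
Reactants: 23 (the diol from step 14)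
Product: 24 (4R,5S)-4-(3-bromoprop-1-en-2-yl)-5-[(1Z,3S,5S)-3-(tert-butyldimethylsilyloxy)-5-hydroxy-2-methyl-6-oxohept-1-en-1-yl]dihydrofuran-2(3H)-one
Conditions: CBr4 (1.1 equiv), PPh3 (1.1 equiv), CH2Cl2, −20 °C
Reagents that add atoms: carbon tetrabromide, BrC(Br)(Br)Br
Why: Appel bromination should take the unhindered primary allylic alcohol in preference to the hindered secondary α-ketol hydroxyl, which must stay free for chelation.

Step 16
Reactants: 24 (the seco bromide from step 15)
Product: 26 (1S,3S,6S,7R,10S)-3-(tert-butyldimethylsilyloxy)-1,10-dihydroxy-8-methylidene-13-norgermacr-4(Z)-en-6,12-olide, via allylindium species 25 (not isolated)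
Conditions: In powder (3 equiv), THF/H2O (1:1), 0.003 M, rt
Reagents that add atoms: none
Why: Indium metal inserts into the allylic C9–Br bond and the resulting σ-allylindium, whose two CH2 termini are interchangeable, adds through a six-membered cyclic transition state to the C10 ketone while trivalent indium is held in a five-membered chelate by the free C1 hydroxyl and the carbonyl oxygen. The closest known reactions are the aqueous indium Barbier allylation of α-hydroxy ketones under chelation control and intramolecular Barbier allylations that close medium rings. The ten-membered carbocycle is closed in a 10-exo-trig mode by attack of C9 on the exocyclic C10=O, with the cis-fused lactone and the (Z)-C4=C5 bond acting as turn elements that bring the chain ends together. The new C10 stereocentre is controlled by the chelate: the allyl group arrives on the carbonyl face flanked by the small C1–H and not by C2, which gives the 1,10-threo diol (10S from 1S). The step needs ring closure to outrun intermolecular allylation and protonolysis, which high dilution and the chelation-activated ketone should secure, and it needs the ketone to be attacked in preference to the lactone, which is inherent because allylindium reagents do not add to esters. Regiochemistry of the allyl unit is not an issue because either terminus gives the same 8-methylidene product.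

Step 17
Reactants: 26 (the macrocyclic diol from step 16)
Product: 27 (1S,3S,6S,7R,10S)-1,3-bis(tert-butyldimethylsilyloxy)-10-hydroxy-8-methylidene-13-norgermacr-4(Z)-en-6,12-olide
Conditions: t-BuMe2SiOTf (1.2 equiv), 2,6-lutidine, CH2Cl2, −78 to −40 °C
Reagents that add atoms: tert-butyldimethylsilyl triflate, CC(C)(C)[Si](C)(C)OS(=O)(=O)C(F)(F)F
Why: The secondary C1 hydroxyl is silylated much faster than the tertiary C10 hydroxyl, which stays free to direct the later reduction.

Step 18
Reactants: 27 (the bis-silyl ether from step 17)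
Product: 29 (1S,3S,6S,7S,10S)-1,3-bis(tert-butyldimethylsilyloxy)-10-hydroxy-8-oxo-13-norgermacr-4(Z)-en-6,12-olide, via ozonide 28 (not isolated)
Conditions: O3, CH2Cl2, −78 °C, Sudan Red 7B end-point; then PPh3, −78 °C to rt; used crude
Reagents that add atoms: ozone, [O-][O+]=O
Why: Ozonolysis should take the electron-rich, unhindered 1,1-disubstituted C8 methylene before the C4=C5 bond, which is deactivated by two allylic C–O bonds and shielded by the 3-silyloxy group, and neutral reductive work-up spares the base-sensitive β-acyloxy β'-hydroxy ketone.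

Step 19
Reactants: 29 (the C8 ketone from step 18)
Product: 31 (1S,3S,6S,7R,8R,10S)-1,3-bis(tert-butyldimethylsilyloxy)-8,10-dihydroxy-13-norgermacr-4(Z)-en-6,12-olide, via diethylborinate 30 (not isolated)
Conditions: Et2BOMe, THF/MeOH (4:1), −78 °C; NaBH4, −78 °C; AcOH quench, then repeated evaporation from MeOH
Reagents that add atoms: none
Why: In this Narasaka–Prasad reduction the diethylboron chelate between the C10 oxygen and the C8 carbonyl fixes a half-chair and external hydride attacks axially, which should give the 8,10-syn diol, that is 8R.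

Step 20
Reactants: 31 (the 8,10-diol from step 19)
Product: 32 (1S,3S,6S,7S,8R,10S)-1,3-bis(tert-butyldimethylsilyloxy)-10-hydroxy-8-(triethylsilyloxy)-13-norgermacr-4(Z)-en-6,12-olide
Conditions: Et3SiCl, imidazole, DMF, 0 °C
Reagents that add atoms: chlorotriethylsilane, CC[Si](Cl)(CC)CC
Why: Silylation of the secondary C8 hydroxyl removes the alkoxide that would otherwise translactonise onto C12 during the enolate chemistry of the next step.

Step 21
Reactants: 32 (the C8 triethylsilyl ether from step 20)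
Product: 35 (1S,3S,6S,7S,8R,10S)-1,3-bis(tert-butyldimethylsilyloxy)-10-hydroxy-8-(triethylsilyloxy)germacra-4(Z),11(13)-dien-6,12-olide, via Mannich base 33 (not isolated), via ammonium iodide 34 (not isolated)
Conditions: LiN(i-Pr)2 (2.5 equiv), THF, −78 °C; Me2N=CH2 iodide, −78 to 0 °C; then MeI, MeOH, rt; then aq. NaHCO3, CH2Cl2, rt
Reagents that add atoms: N,N-dimethylmethyleneiminium iodide (Eschenmoser's salt), C=[N+](C)C.[I-]
Why: In this Eschenmoser–Mannich methylenation the lithium enolate of the only enolisable carbonyl (the 10-OH is carried as its lithium alkoxide) is aminomethylated at C11, and elimination of the quaternised amine can only give the exocyclic C11=C13 bond.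

Step 22
Reactants: 35 (the α-methylene lactone from step 21)
Product: 36 (1S,3S,6S,7R,8R,10S)-1,3-bis(tert-butyldimethylsilyloxy)-8,10-dihydroxygermacra-4(Z),11(13)-dien-6,12-olide
Conditions: PPTS (cat.), MeOH, 0 °C
Reagents that add atoms: none
Why: Mild acidic methanolysis removes the triethylsilyl ether selectively and avoids the basic conditions under which a free C8 hydroxyl could translactonise.

Step 23
Reactants: 36 (the C8 alcohol from step 22); 37 angelic acid
Product: 39 (1S,3S,6S,7R,8R,10S)-8-angeloyloxy-1,3-bis(tert-butyldimethylsilyloxy)-10-hydroxygermacra-4(Z),11(13)-dien-6,12-olide, via mixed anhydride 38 (not isolated)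
Conditions: 37, 2,4,6-trichlorobenzoyl chloride, Et3N, toluene, rt; then 36, 75 °C
Reagents that add atoms: none
Why: Yamaguchi-type esterification through the mixed anhydride, run without DMAP so that the (Z)-angelate is not isomerised to the tiglate, acylates only the secondary 8-OH and leaves the tertiary 10-OH.

Step 24
Reactants: 39 (the 8-angelate from step 23)
Product: 40 (1S,3S,6S,7R,8R,10S)-8-angeloyloxy-1,3,10-trihydroxygermacra-4(Z),11(13)-dien-6,12-olide
Conditions: HF·pyridine, pyridine, THF, 0 °C to rt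
Reagents that add atoms: none
Why: Buffered fluoride cleaves both silyl ethers under weakly acidic conditions that spare the angelate, the α-methylene lactone and the tertiary alcohol.

Step 25
Reactants: 40 (the triol from step 24)
Product: 41 CNP0271189.1, (1S,6S,7R,8R,10S)-8-angeloyloxy-1,10-dihydroxy-3-oxogermacra-4(Z),11(13)-dien-6,12-olide
Conditions: MnO2 (excess), CH2Cl2, rt
Reagents that add atoms: none
Why: MnO2 oxidises only the allylic C3 alcohol to the (Z)-enone and leaves the saturated 1-OH and the tertiary 10-OH, which is why C1 and C3 can be unmasked together.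

**Compound list**
1 | but-2-yn-1-ol | CC#CCO | starting material
2 | sodium 3-methyl-2,2-bis(2-methoxyethoxy)-2,5-dihydro-1,2-oxaaluminol-2-uide (cyclic vinylalanate) | [Na+].CC1=CCO[Al-]1(OCCOC)OCCOC | intermediate
3 | (Z)-3-iodobut-2-en-1-ol | OC/C=C(/C)I | intermediate
4 | (Z)-3-iodobut-2-enal | O=C/C=C(/C)I | intermediate
5 | 4-methylpent-3-enoic acid | CC(C)=CCC(=O)O | starting material
6 | methyl 4-methylpent-3-enoate | COC(=O)CC=C(C)C | intermediate
7 | methyl (E)-5-hydroxy-4-methylpent-3-enoate | COC(=O)C/C=C(\C)CO | intermediate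
8 | methyl (E)-5-bromo-4-methylpent-3-enoate | COC(=O)C/C=C(\C)CBr | intermediate
9 | (E)-allylchromium dichloride from 8 (trivalent chromium, chiral ligand omitted) | COC(=O)C/C=C(\C)C[Cr](Cl)Cl | intermediate
10 | methyl (3R,4R,5Z)-6-iodo-3-(prop-1-en-2-yl)-4-(trimethylsilyloxy)hept-5-enoate | COC(=O)C[C@H](C(C)=C)[C@@H](O[Si](C)(C)C)/C=C(/C)I | intermediate
11 | methyl (3R,4R,5Z)-4-hydroxy-6-iodo-3-(prop-1-en-2-yl)hept-5-enoate | COC(=O)C[C@H](C(C)=C)[C@@H](O)/C=C(/C)I | intermediate
12 | (4R,5R)-5-[(Z)-2-iodoprop-1-en-1-yl]-4-(prop-1-en-2-yl)dihydrofuran-2(3H)-one | O=C1C[C@H](C(C)=C)[C@@H](O1)/C=C(/C)I | intermediate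
13 | (4R,5R)-4-(3-hydroxyprop-1-en-2-yl)-5-[(Z)-2-iodoprop-1-en-1-yl]dihydrofuran-2(3H)-one | O=C1C[C@H](C(=C)CO)[C@@H](O1)/C=C(/C)I | intermediate
14 | (4R,5R)-5-[(Z)-2-iodoprop-1-en-1-yl]-4-[3-(triethylsilyloxy)prop-1-en-2-yl]dihydrofuran-2(3H)-one | O=C1C[C@H](C(=C)CO[Si](CC)(CC)CC)[C@@H](O1)/C=C(/C)I | intermediate
15 | (S)-3-hydroxydihydrofuran-2(3H)-one ((S)-α-hydroxy-γ-butyrolactone) | O[C@H]1CCOC1=O | starting material
16 | (S)-3-(triethylsilyloxy)dihydrofuran-2(3H)-one | CC[Si](CC)(CC)O[C@H]1CCOC1=O | intermediate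
17 | lithium (3S)-2-methyl-3-(triethylsilyloxy)tetrahydrofuran-2-olate (C2 not defined) | [Li+].CC1([O-])OCC[C@@H]1O[Si](CC)(CC)CC | intermediate
18 | (S)-5-hydroxy-3-(triethylsilyloxy)pentan-2-one | CC(=O)[C@@H](O[Si](CC)(CC)CC)CCO | intermediate
19 | (S)-4-oxo-3-(triethylsilyloxy)pentanal | CC(=O)[C@@H](O[Si](CC)(CC)CC)CC=O | intermediate
20 | (Z)-alkenylchromium dichloride from 14 (trivalent chromium) | O=C1C[C@H](C(=C)CO[Si](CC)(CC)CC)[C@@H](O1)/C=C(/C)[Cr](Cl)Cl | intermediate
21 | (4R,5S)-5-[(1Z,3S,5S)-3-hydroxy-2-methyl-6-oxo-5-(triethylsilyloxy)hept-1-en-1-yl]-4-[3-(triethylsilyloxy)prop-1-en-2-yl]dihydrofuran-2(3H)-one | O=C1C[C@H](C(=C)CO[Si](CC)(CC)CC)[C@@H](O1)/C=C(/C)[C@@H](O)C[C@H](O[Si](CC)(CC)CC)C(C)=O | intermediate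
22 | (4R,5S)-5-[(1Z,3S,5S)-3-(tert-butyldimethylsilyloxy)-2-methyl-6-oxo-5-(triethylsilyloxy)hept-1-en-1-yl]-4-[3-(triethylsilyloxy)prop-1-en-2-yl]dihydrofuran-2(3H)-one | O=C1C[C@H](C(=C)CO[Si](CC)(CC)CC)[C@@H](O1)/C=C(/C)[C@@H](O[Si](C)(C)C(C)(C)C)C[C@H](O[Si](CC)(CC)CC)C(C)=O | intermediate
23 | (4R,5S)-5-[(1Z,3S,5S)-3-(tert-butyldimethylsilyloxy)-5-hydroxy-2-methyl-6-oxohept-1-en-1-yl]-4-(3-hydroxyprop-1-en-2-yl)dihydrofuran-2(3H)-one | O=C1C[C@H](C(=C)CO)[C@@H](O1)/C=C(/C)[C@@H](O[Si](C)(C)C(C)(C)C)C[C@H](O)C(C)=O | intermediate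
24 | (4R,5S)-4-(3-bromoprop-1-en-2-yl)-5-[(1Z,3S,5S)-3-(tert-butyldimethylsilyloxy)-5-hydroxy-2-methyl-6-oxohept-1-en-1-yl]dihydrofuran-2(3H)-one (key-step precursor) | O=C1C[C@H](C(=C)CBr)[C@@H](O1)/C=C(/C)[C@@H](O[Si](C)(C)C(C)(C)C)C[C@H](O)C(C)=O | intermediate
25 | allylindium dibromide from 24 (trivalent indium, one component of the sesquibromide) | O=C1C[C@H](C(=C)C[In](Br)Br)[C@@H](O1)/C=C(/C)[C@@H](O[Si](C)(C)C(C)(C)C)C[C@H](O)C(C)=O | intermediate
26 | (1S,3S,6S,7R,10S)-3-(tert-butyldimethylsilyloxy)-1,10-dihydroxy-8-methylidene-13-norgermacr-4(Z)-en-6,12-olide (key-step product) | O=C1C[C@H]2[C@@H](O1)/C=C(/C)[C@@H](O[Si](C)(C)C(C)(C)C)C[C@H](O)[C@@](C)(O)CC2=C | intermediate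
27 | (1S,3S,6S,7R,10S)-1,3-bis(tert-butyldimethylsilyloxy)-10-hydroxy-8-methylidene-13-norgermacr-4(Z)-en-6,12-olide | O=C1C[C@H]2[C@@H](O1)/C=C(/C)[C@@H](O[Si](C)(C)C(C)(C)C)C[C@H](O[Si](C)(C)C(C)(C)C)[C@@](C)(O)CC2=C | intermediate
28 | spiro-1,2,4-trioxolane (ozonide) at C8 of 27 (C8 not defined) | O=C1C[C@H]2[C@@H](O1)/C=C(/C)[C@@H](O[Si](C)(C)C(C)(C)C)C[C@H](O[Si](C)(C)C(C)(C)C)[C@@](C)(O)CC23OCOO3 | intermediate
29 | (1S,3S,6S,7S,10S)-1,3-bis(tert-butyldimethylsilyloxy)-10-hydroxy-8-oxo-13-norgermacr-4(Z)-en-6,12-olide | O=C1C[C@H]2[C@@H](O1)/C=C(/C)[C@@H](O[Si](C)(C)C(C)(C)C)C[C@H](O[Si](C)(C)C(C)(C)C)[C@@](C)(O)CC2=O | intermediate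
30 | 10-O-diethylboryl derivative of 29 | O=C1C[C@H]2[C@@H](O1)/C=C(/C)[C@@H](O[Si](C)(C)C(C)(C)C)C[C@H](O[Si](C)(C)C(C)(C)C)[C@@](C)(OB(CC)CC)CC2=O | intermediate
31 | (1S,3S,6S,7R,8R,10S)-1,3-bis(tert-butyldimethylsilyloxy)-8,10-dihydroxy-13-norgermacr-4(Z)-en-6,12-olide | O=C1C[C@H]2[C@@H](O1)/C=C(/C)[C@@H](O[Si](C)(C)C(C)(C)C)C[C@H](O[Si](C)(C)C(C)(C)C)[C@@](C)(O)C[C@H]2O | intermediate
32 | (1S,3S,6S,7S,8R,10S)-1,3-bis(tert-butyldimethylsilyloxy)-10-hydroxy-8-(triethylsilyloxy)-13-norgermacr-4(Z)-en-6,12-olide | O=C1C[C@H]2[C@@H](O1)/C=C(/C)[C@@H](O[Si](C)(C)C(C)(C)C)C[C@H](O[Si](C)(C)C(C)(C)C)[C@@](C)(O)C[C@H]2O[Si](CC)(CC)CC | intermediate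
33 | 11-(dimethylaminomethyl) derivative of 32 (C11 epimers) | O=C1C(CN(C)C)[C@H]2[C@@H](O1)/C=C(/C)[C@@H](O[Si](C)(C)C(C)(C)C)C[C@H](O[Si](C)(C)C(C)(C)C)[C@@](C)(O)C[C@H]2O[Si](CC)(CC)CC | intermediate
34 | 11-(trimethylammoniomethyl) iodide from 33 (C11 epimers) | [I-].O=C1C(C[N+](C)(C)C)[C@H]2[C@@H](O1)/C=C(/C)[C@@H](O[Si](C)(C)C(C)(C)C)C[C@H](O[Si](C)(C)C(C)(C)C)[C@@](C)(O)C[C@H]2O[Si](CC)(CC)CC | intermediate
35 | (1S,3S,6S,7S,8R,10S)-1,3-bis(tert-butyldimethylsilyloxy)-10-hydroxy-8-(triethylsilyloxy)germacra-4(Z),11(13)-dien-6,12-olide | O=C1C(=C)[C@H]2[C@@H](O1)/C=C(/C)[C@@H](O[Si](C)(C)C(C)(C)C)C[C@H](O[Si](C)(C)C(C)(C)C)[C@@](C)(O)C[C@H]2O[Si](CC)(CC)CC | intermediate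
36 | (1S,3S,6S,7R,8R,10S)-1,3-bis(tert-butyldimethylsilyloxy)-8,10-dihydroxygermacra-4(Z),11(13)-dien-6,12-olide | O=C1C(=C)[C@H]2[C@@H](O1)/C=C(/C)[C@@H](O[Si](C)(C)C(C)(C)C)C[C@H](O[Si](C)(C)C(C)(C)C)[C@@](C)(O)C[C@H]2O | intermediate
37 | angelic acid, (Z)-2-methylbut-2-enoic acid | C/C=C(/C)C(=O)O | starting material
38 | angelic 2,4,6-trichlorobenzoic anhydride | C/C=C(/C)C(=O)OC(=O)c1c(Cl)cc(Cl)cc1Cl | intermediate
39 | (1S,3S,6S,7R,8R,10S)-8-angeloyloxy-1,3-bis(tert-butyldimethylsilyloxy)-10-hydroxygermacra-4(Z),11(13)-dien-6,12-olide | O=C1C(=C)[C@H]2[C@@H](O1)/C=C(/C)[C@@H](O[Si](C)(C)C(C)(C)C)C[C@H](O[Si](C)(C)C(C)(C)C)[C@@](C)(O)C[C@H]2OC(=O)/C(C)=C\C | intermediate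
40 | (1S,3S,6S,7R,8R,10S)-8-angeloyloxy-1,3,10-trihydroxygermacra-4(Z),11(13)-dien-6,12-olide | O=C1C(=C)[C@H]2[C@@H](O1)/C=C(/C)[C@@H](O)C[C@H](O)[C@@](C)(O)C[C@H]2OC(=O)/C(C)=C\C | intermediate
41 | CNP0271189.1, (1S,6S,7R,8R,10S)-8-angeloyloxy-1,10-dihydroxy-3-oxogermacra-4(Z),11(13)-dien-6,12-olide | C=C1C(=O)O[C@H]2/C=C(/C)C(=O)C[C@H](O)[C@@](C)(O)C[C@@H](OC(=O)/C(C)=C\C)[C@@H]12 | target

**Step count and risks**
Total: 25 steps. Longest linear sequence: 20 steps (5 to 41 through steps 3–8 and 12–25).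

Steps most likely to fail:

1. Step 16 (ring closure). The slow end-to-end closure of a ten-membered ring may be outrun by protonolysis of the allylindium or by intermolecular allylation, and ring strain may erode chelation control at C10. Fallback: from 24, palladium-catalysed exchange of the bromide with hexabutylditin (Pd(PPh3)4, THF, 50 °C) gives the allylstannane (4R,5S)-5-[(1Z,3S,5S)-3-(tert-butyldimethylsilyloxy)-5-hydroxy-2-methyl-6-oxohept-1-en-1-yl]-4-[3-(tributylstannyl)prop-1-en-2-yl]dihydrofuran-2(3H)-one F1. This is cyclised under homogeneous Lewis-acid conditions (MgBr2·OEt2, CH2Cl2, 0.002 M, −20 °C), a chelation-controlled open-transition-state allylstannane addition that forms the same C9–C10 bond without a metal surface or a protic medium, and returns to the route at 26.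

2. Step 6 (anti-allylation). The equilibrating allylchromium may leak into the syn manifold, and enantiofacial discrimination on the small (Z)-β-iodo enal may be incomplete. Fallback: from 8, zerovalent-palladium-catalysed borylation (bis(pinacolato)diboron, Pd2(dba)3, THF, 60 °C) gives the configurationally fixed methyl (E)-4-methyl-5-(4,4,5,5-tetramethyl-1,3,2-dioxaborolan-2-yl)pent-3-enoate F2. Chiral phosphoric acid catalysed allylboration of 4 (TRIP, toluene, −30 °C) then proceeds through a closed chair transition state in which the (E)-geometry alone fixes the anti relationship, giving the O-boryl adduct methyl (3R,4R,5Z)-6-iodo-3-(prop-1-en-2-yl)-4-[(4,4,5,5-tetramethyl-1,3,2-dioxaborolan-2-yl)oxy]hept-5-enoate F3. Aqueous work-up returns to the route at 11, which lactonises to 12 as in step 6.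

3. Step 19 (C8 reduction). If the ten-membered ring cannot accommodate the half-chair boron chelate, hydride may be delivered to the other face of C8; base-induced loss of the β-acyloxy lactone oxygen is a second hazard. Fallback: from 29, the reduction is run as before and the 8-epimeric alcohol (1S,3S,6S,7R,8S,10S)-1,3-bis(tert-butyldimethylsilyloxy)-8,10-dihydroxy-13-norgermacr-4(Z)-en-6,12-olide F4 is inverted instead of being resubmitted. Mitsunobu esterification with chloroacetic acid (PPh3, DIAD, toluene, 0 °C) gives the 8R chloroacetate (1S,3S,6S,7R,8R,10S)-1,3-bis(tert-butyldimethylsilyloxy)-8-(chloroacetoxy)-10-hydroxy-13-norgermacr-4(Z)-en-6,12-olide F5, and neutral cleavage with thiourea (NaHCO3, EtOH/THF) returns to the route at 31.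

**Further compounds**
F1 | step 16 | (4R,5S)-5-[(1Z,3S,5S)-3-(tert-butyldimethylsilyloxy)-5-hydroxy-2-methyl-6-oxohept-1-en-1-yl]-4-[3-(tributylstannyl)prop-1-en-2-yl]dihydrofuran-2(3H)-one | O=C1C[C@H](C(=C)C[Sn](CCCC)(CCCC)CCCC)[C@@H](O1)/C=C(/C)[C@@H](O[Si](C)(C)C(C)(C)C)C[C@H](O)C(C)=O
F2 | step 6 | methyl (E)-4-methyl-5-(4,4,5,5-tetramethyl-1,3,2-dioxaborolan-2-yl)pent-3-enoate | COC(=O)C/C=C(\C)CB1OC(C)(C)C(C)(C)O1
F3 | step 6 | methyl (3R,4R,5Z)-6-iodo-3-(prop-1-en-2-yl)-4-[(4,4,5,5-tetramethyl-1,3,2-dioxaborolan-2-yl)oxy]hept-5-enoate | COC(=O)C[C@H](C(C)=C)[C@@H](OB1OC(C)(C)C(C)(C)O1)/C=C(/C)I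
F4 | step 19 | (1S,3S,6S,7R,8S,10S)-1,3-bis(tert-butyldimethylsilyloxy)-8,10-dihydroxy-13-norgermacr-4(Z)-en-6,12-olide | O=C1C[C@H]2[C@@H](O1)/C=C(/C)[C@@H](O[Si](C)(C)C(C)(C)C)C[C@H](O[Si](C)(C)C(C)(C)C)[C@@](C)(O)C[C@@H]2O
F5 | step 19 | (1S,3S,6S,7R,8R,10S)-1,3-bis(tert-butyldimethylsilyloxy)-8-(chloroacetoxy)-10-hydroxy-13-norgermacr-4(Z)-en-6,12-olide | O=C1C[C@H]2[C@@H](O1)/C=C(/C)[C@@H](O[Si](C)(C)C(C)(C)C)C[C@H](O[Si](C)(C)C(C)(C)C)[C@@](C)(O)C[C@H]2OC(=O)CCl
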